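Does more scavenger change how much of the starting complex has reacted by 4.0 d?

| setting | eta | theta | beta | alder | elm |
|---|---|---|---|---|---|
| starting complex | 0.10 M | 0.10 M | 0.10 M | 0.10 M | 0.10 M |
| incoming ligand | 0.13 M | 0.13 M | 0.13 M | 0.130 M | 0.130 M |
| scavenger | 0.16 M | 0.18 M | 0.23 M | 0.150 M | 0.200 M |
| remark | run made earlier | run made earlier | run made earlier |  |  |
| time |  |  |  | 4.0 d | 4.0 d |

| run | time / d | starting complex / % | complex with one exchanged / % |
|---|---|---|---|
| eta | 0.208 | 82 | 8 |
| eta | 0.500 | 72 | 12 |
| eta | 1.25 | 53 | 14 |
| eta | 3.00 | 41 | 11 |
| theta | 0.333 | 75 | 11 |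
| theta | 1.04 | 59 | 12 |
| theta | 1.67 | 54 | 8 |
| theta | 3.00 | 42 | 5 |
| beta | 0.333 | 77 | 15 |
| beta | 1.04 | 60 | 14 |
| beta | 1.67 | 51 | 7 |
| beta | 3.00 | 39 | 10 |

(scatter of a reading: 2 percentage points)

1. part of the starting complex that has reacted at the end, alder
2. part of the starting complex that has reacted at the end, elm
3. what raising the concentration of scavenger from its lowest to its highest value here does to the part of the starting complex that has reacted (changes below 5 percentage points count as none) (it rises / no change / it falls)



At 3.00 d the earlier runs held 41%, 42% and 39% of the starting complex, with scavenger rising from 0.16 M to 0.23 M. Those readings spread over 3 percentage points against a scatter of 2 points, so I expected no trend. In eta at 1.25 d, 47.0% had reacted, but complex with one exchanged read 14%, less than that. So I counted two ligands per complex reacted, and on that count the incoming ligand was the limiting reagent.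

My measure was the fraction of the charged starting complex that the incoming ligand can carry through both exchanges, the two-ligand share: 65.0%. Eta had reached 59.0% at 3.00 d, so I committed to about that share for alder and elm.

The forecast gave 63% for alder, 63% for elm and no change, a little below my share. Its ground was: “Each starting complex therefore uses about two ligands”.

Alder gave 63.2% and elm 65.4%, a change of 2.2 points: no change. Free incoming ligand stood at 13% of its charge in alder and 12% in elm at 4.00 d. Moved one at a time by one factor, up or down, the settings tried shifted alder at most by these amounts: incoming ligand (9.1 points), then starting complex (7.7 points), then time (4.4 points), then scavenger (2.5 points).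

    starting complex + incoming ligand ⇌ leaving ligand + complex with one exchanged (K = 0.140, k = 0.00529 M⁻¹ min⁻¹)
    starting complex + complex with one exchanged → side product (k = 0.00149 M⁻¹ min⁻¹)
    complex with one exchanged + incoming ligand ⇌ leaving ligand + complex with two exchanged (K = 4.70, k = 0.0265 M⁻¹ min⁻¹)
    scavenger + leaving ligand → scavenged by-product (k = 0.0366 M⁻¹ min⁻¹)
    leaving ligand + incoming ligand ⇌ idle adduct, settled at all times (K = 102 M⁻¹)

I reckoned the same share for a neighbour of elm with 0.040 M of starting complex, all else held. It came to 162%, above the whole charge. That flask reached 87.7% reacted at 4.00 d, more than elm, with 43.5% of its incoming ligand left.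

The earlier runs and the new flask are calculated with made-up constants; scatter was added.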